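I must choose for the next run between charging more free base and charging more nucleophile, so I first ask what sets the rate.

electrophile 0.26 M; nucleophile 0.780 M; free base 0.208 M; time 2.0 d

    electrophile + nucleophile → acid set free + target (k1 = 6.73 × 10⁻⁵ /M/s)
    nucleophile + acid set free ⇌ protonated nucleophile, settled at all times (K2 = 1040 /M)
    acid set free + free base ⇌ salt of the base, settled at all times (K3 = 5.0 /M)
    electrophile + acid set free ⇌ idle adduct, settled at all times (K4 = 930 /M)
    electrophile + target → side product (k5 = 3.17 × 10⁻⁵ /M/s)

- a species is counted by the electrophile in it: one side product counts as two
- amounts and yields of acid set free count idle adduct too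
- run time (flask): 2.0 d

1. part of the electrophile that has reacted at 2.0 d
2. share of the unused nucleophile that is free and not bound as protonated nucleophile, at 2.0 d

Step 1 is first order in free [nucleophile]. The acid set free goes to the nucleophile, not the free base, since K2[nucleophile] at the start is 810 and K3[free base] is 1.0. So each electrophile taken by step 1 costs two nucleophile: one goes into target, and one is bound as protonated nucleophile. That leaves 0.260 M, the reserve, which is what stays free once each charged electrophile has cost its two. The reserve is positive, so in my reckoning the electrophile stops first and [nucleophile] stays above the reserve. I then treat the electrophile as pseudo-first-order, with k1 times the reserve as its constant. That gives 95.1 % reacted at 2.0 d. The reserve over the unused nucleophile gives 50.0 % free. I leave out step 5 and the idle adduct. With 1.04 M of nucleophile charged, the reserve is 0.520 M, and the same reckoning gives 99.8 % reacted at 2.0 d. So I charge more nucleophile and no more free base, whose K3[free base] stands far below K2[nucleophile].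

The forecast gives 98 % (94 % to 99.5 %) and 59 % (56 % to 62 %), above both my figures, and its ground reads: “The base is far too weak to compete”.

The flask gives 98.9 % reacted and 58.7 % free.

In this flask step 1 uses electrophile 11 times as fast as step 5 at 0.166 d, but 3.3 times as fast at 2.00 d, when side product stands at 19.3 %. Step 1 has then run 0.230 M of the 0.26 M charged, so the reserve becomes 41.0 % of the charge instead of 0.260 M, and the nucleophile left is 41 %. In the neighbour flask with 0.10 M of electrophile, the reserve is 74.4 % of the charge, and with side product at 6.61 % the nucleophile left is 75 %.

(All constants are made up; the rest is arithmetic.)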